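**Retrosynthetic overview**
1. The methylene bridge between the two pyranone C3 atoms is cut last: the Mannich base 20 of the tetralone half alkylates C3 of the naphthalene half 19.
2. The naphthalene half is the dehydrated form of the tetralone half, so one racemic tetralone 17 serves both: resolution gives (3R,4R)-18, and the other enantiomer is aromatised to achiral 19.
3. The tetralone ring comes from an anionic [3+3] annulation of bromoarene 10 with silyl enol ether 12 of ethyl benzoylacetate: acylation joins aryl C8a to C1, then a Michael closure joins C4 to C3 and sets both stereocentres (relative configuration).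
4. Enabling feature (tetralone numbering: C1 ketone, C3 carbinol, C4 CH carrying the pyranone, C8 phenol carbon): C8a, between oxygenated C8 and C4a, and the C4–H, flanked by the arene and pyranone C6 and vinylogous to the lactone C=O, form a latent 1,3-dinucleophile; C1–C2–C3(Ph) is a benzoylacetyl 1,3-dielectrophile.
5. Ring order: pyranone (acylketene lactonisation), then the cyclohexanone ring of the tetralone (key step), then the second naphthalene ring by dehydration, then union through CH2.

Key step: step 7

Remark: the pseudo-enantiomer of the cinchona base in step 10 is chosen so that its less soluble salt holds the (3R,4R) acid.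

Step 1
Reactants: 1 2-bromo-3-hydroxybenzaldehyde
Product: 2 3-(benzyloxy)-2-bromobenzaldehyde
Conditions: BnBr, K2CO3, DMF, rt
Reagents that add atoms: benzyl bromide, BrCc1ccccc1
Why: Williamson ether synthesis on the phenoxide gives a benzyl ether that should survive base, t-BuLi at −78 °C and 110 °C and is removed later by hydrogenolysis.

Step 2
Reactants: 2 3-(benzyloxy)-2-bromobenzaldehyde
Product: 4 2-[3-(benzyloxy)-2-bromophenyl]acetaldehyde, via enol ether 3 (not isolated)
Conditions: Ph3P(Cl)CH2OMe, KOt-Bu, THF, 0 °C; then 2 M HCl, THF, 50 °C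
Reagents that add atoms: (methoxymethyl)triphenylphosphonium chloride, COC[P+](c1ccccc1)(c1ccccc1)c1ccccc1.[Cl-]; water, O
Why: Wittig methoxymethylenation followed by acid hydrolysis of the enol ether should give the one-carbon homologated aldehyde, which is used crude.

Step 3
Reactants: 4 2-[3-(benzyloxy)-2-bromophenyl]acetaldehyde
Product: 5 2-[3-(benzyloxy)-2-bromophenyl]acetic acid
Conditions: NaClO2, NaH2PO4, 2-methyl-2-butene, t-BuOH/H2O, 0 °C to rt
Reagents that add atoms: sodium chlorite, [Na+].[O-]Cl=O
Why: Pinnick oxidation converts the enolisable aldehyde to the acid without touching the aryl bromide, the alkene scavenger keeping hypochlorite away from the electron-rich arene.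

Step 4
Reactants: 5 2-[3-(benzyloxy)-2-bromophenyl]acetic acid; 6 2,2,6-trimethyl-4H-1,3-dioxin-4-one
Product: 8 6-{3-[3-(benzyloxy)-2-bromophenyl]-2-oxopropyl}-2,2-dimethyl-4H-1,3-dioxin-4-one, via acyl imidazolide 7 (not isolated)
Conditions: 5, CDI, THF, rt; added to 6 + LiN(SiMe3)2 (2.2 equiv), THF, −78 °C; then 1 M HCl
Reagents that add atoms: none
Why: Crossed Claisen-type C-acylation of the vinylogous lithium enolate of the dioxinone at its methyl carbon by the acyl imidazolide, the second equivalent of enolate absorbing the acidic product.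

Step 5
Reactants: 8 6-{3-[3-(benzyloxy)-2-bromophenyl]-2-oxopropyl}-2,2-dimethyl-4H-1,3-dioxin-4-one
Product: 10 6-{[3-(benzyloxy)-2-bromophenyl]methyl}-4-hydroxy-2H-pyran-2-one, via acylketene 9 (not isolated)
Conditions: toluene, 110 °C
Reagents that add atoms: none
Why: Thermal retro-[4+2] of the dioxinone releases acetone and an acylketene, which the enol oxygen of the δ-ketone should capture to close the 4-hydroxy-2-pyranone.

Step 6
Reactants: 11 ethyl 3-oxo-3-phenylpropanoate
Product: 12 ethyl (2Z)-3-phenyl-3-[(triethylsilyl)oxy]prop-2-enoate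
Conditions: Et3SiOTf, Et3N, CH2Cl2, 0 °C
Reagents that add atoms: triethylsilyl trifluoromethanesulfonate, CC[Si](CC)(CC)OS(=O)(=O)C(F)(F)F
Why: O-silylation of the chelated enol of the β-keto ester (soft enolisation) should give the Z silyl enol ether, which removes the acidic CH2 and turns the ketone carbon into a Michael acceptor carbon.

Step 7
Reactants: 10 6-{[3-(benzyloxy)-2-bromophenyl]methyl}-4-hydroxy-2H-pyran-2-one; 12 ethyl (2Z)-3-phenyl-3-[(triethylsilyl)oxy]prop-2-enoate
Product: 15 rac-(3R,4S)-8-(benzyloxy)-4-(4-hydroxy-2-oxo-2H-pyran-6-yl)-3-phenyl-3-[(triethylsilyl)oxy]-3,4-dihydronaphthalen-1(2H)-one, via trilithio arene 13 (not isolated), via silyloxy enone 14 (not isolated)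
Conditions: t-BuLi (4.1 equiv), THF, −78 °C; then 12 (1.1 equiv), −78 to −50 °C; AcOH, −78 °C
Reagents that add atoms: none
Why: Proposed new method: four equivalents of t-BuLi should turn 10 into trilithio species 13 (pyranonate O–Li, aryl C–Li by Br–Li exchange, pyranone-stabilised benzylic C–Li); the aryllithium carbon, the hardest nucleophile, adds to the ester carbonyl of 12, loss of ethoxide gives aryl ketone 14, and the benzylic carbanion then adds to the silyloxy-bearing enone carbon in a 6-endo-trig Michael closure of the cyclohexanone ring. The closest known reaction types are the aryllithium/ester ketone synthesis after halogen–lithium exchange (Parham-type acylation), the Michael half of the Staunton–Weinreb annulation and the 6-endo-trig closure of 2'-hydroxychalcones to flavanones; what is new is a β-silyloxy enone as acceptor with retention of the silyloxy group, which gives a protected tertiary aldol that cannot revert by retro-aldol, whereas a free 1,3-diketone would sit as an unreactive enolate under base. The closure should be driven by the exchange of a high-energy carbanion of the pyranonate dianion for an aryl ketone enolate, and the cold quench is needed before that enolate expels silanolate (E1cB) and aromatises to the naphthol. Both stereocentres arise in the Michael step: the Z enol ether should place phenyl pseudo-equatorial and the silyloxy group pseudo-axial, and the pyranone at the benzylic carbon should take the pseudo-axial position to avoid peri strain with the neighbouring aryl C–H, which gives the trans arrangement of silyloxy and pyranone found in the target; the step is racemic and the absolute configuration is fixed in step 10. Site selectivity rests on the bromine (only that carbon becomes the aryl anion), on the di-ortho-substituted ketone (no second addition) and on ring size (only the benzylic carbon reaches the β-carbon).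

Step 8
Reactants: 15 rac-(3R,4S)-8-(benzyloxy)-4-(4-hydroxy-2-oxo-2H-pyran-6-yl)-3-phenyl-3-[(triethylsilyl)oxy]-3,4-dihydronaphthalen-1(2H)-one
Product: 16 rac-(3R,4S)-8-hydroxy-4-(4-hydroxy-2-oxo-2H-pyran-6-yl)-3-phenyl-3-[(triethylsilyl)oxy]-3,4-dihydronaphthalen-1(2H)-one
Conditions: H2 (1 atm), 10% Pd/C, EtOAc, rt
Reagents that add atoms: none
Why: Hydrogenolysis of the aryl benzyl ether under neutral conditions should be faster than reduction of the pyranone, the aryl ketone or the tertiary silyl ether.

Step 9
Reactants: 16 rac-(3R,4S)-8-hydroxy-4-(4-hydroxy-2-oxo-2H-pyran-6-yl)-3-phenyl-3-[(triethylsilyl)oxy]-3,4-dihydronaphthalen-1(2H)-one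
Product: 17 rac-(3R,4R)-3,8-dihydroxy-4-(4-hydroxy-2-oxo-2H-pyran-6-yl)-3-phenyl-3,4-dihydronaphthalen-1(2H)-one
Conditions: HF·pyridine, pyridine, THF, 0 °C to rt
Reagents that add atoms: none
Why: Fluoride-mediated cleavage of the tertiary triethylsilyl ether in a buffered, non-basic medium should free the aldol hydroxyl without retro-aldol or β-elimination (the descriptor at C4 changes only because the CIP priorities change).

Step 10
Reactants: 17 rac-(3R,4R)-3,8-dihydroxy-4-(4-hydroxy-2-oxo-2H-pyran-6-yl)-3-phenyl-3,4-dihydronaphthalen-1(2H)-one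
Product: 18 (3R,4R)-3,8-dihydroxy-4-(4-hydroxy-2-oxo-2H-pyran-6-yl)-3-phenyl-3,4-dihydronaphthalen-1(2H)-one
Conditions: quinine or quinidine (1 equiv, the one that gives the (3R,4R) acid), EtOAc/acetone, crystallise; salt, then 1 M citric acid/EtOAc
Reagents that add atoms: none
Why: Classical resolution through diastereomeric salts of the acidic 4-hydroxypyranone with a cinchona base, as is done for 4-hydroxycoumarin-type acids, should select the absolute configuration at both centres, and the enantiomer left in the mother liquor is not lost because it feeds step 11.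

Step 11
Reactants: 17 rac-(3R,4R)-3,8-dihydroxy-4-(4-hydroxy-2-oxo-2H-pyran-6-yl)-3-phenyl-3,4-dihydronaphthalen-1(2H)-one (the enantiomer recovered from step 10 is added to this portion)
Product: 19 6-(4,5-dihydroxy-2-phenylnaphthalen-1-yl)-4-hydroxy-2H-pyran-2-one
Conditions: TsOH·H2O (10 mol%), toluene, 80 °C
Reagents that add atoms: none
Why: Acid-catalysed β-elimination of water from the tertiary benzylic aldol and tautomerisation of the resulting enone should give the 1-naphthol, which removes both stereocentres so that either enantiomer can be used.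

Step 12
Reactants: 18 (3R,4R)-3,8-dihydroxy-4-(4-hydroxy-2-oxo-2H-pyran-6-yl)-3-phenyl-3,4-dihydronaphthalen-1(2H)-one
Product: 20 (3R,4R)-4-{3-[(dimethylamino)methyl]-4-hydroxy-2-oxo-2H-pyran-6-yl}-3,8-dihydroxy-3-phenyl-3,4-dihydronaphthalen-1(2H)-one
Conditions: CH2(NMe2)2 (1.05 equiv), CH2Cl2, 0 °C to rt
Reagents that add atoms: bis(dimethylamino)methane, CN(C)CN(C)C
Why: Mannich aminomethylation at C3 of the 4-hydroxypyranone, the only strongly nucleophilic carbon of 18, after the acidic enol has ionised the aminal to the iminium ion; the stereocentres are not involved.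

Step 13
Reactants: 20 (3R,4R)-4-{3-[(dimethylamino)methyl]-4-hydroxy-2-oxo-2H-pyran-6-yl}-3,8-dihydroxy-3-phenyl-3,4-dihydronaphthalen-1(2H)-one; 19 6-(4,5-dihydroxy-2-phenylnaphthalen-1-yl)-4-hydroxy-2H-pyran-2-one
Product: 21 wailupemycin I, (3R,4R)-4-(3-{[6-(4,5-dihydroxy-2-phenylnaphthalen-1-yl)-4-hydroxy-2-oxo-2H-pyran-3-yl]methyl}-4-hydroxy-2-oxo-2H-pyran-6-yl)-3,8-dihydroxy-3-phenyl-3,4-dihydronaphthalen-1(2H)-one
Conditions: 19 (1.2 equiv), 1,4-dioxane, 60 °C
Reagents that add atoms: none
Why: Thermal loss of dimethylamine from the Mannich base should give the 3-methylene-pyran-2,4-dione (a quinone-methide-type acceptor), which C3 of the second 4-hydroxypyranone intercepts by Michael addition under near-neutral conditions that leave the aldol stereocentres alone.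

**Compound list**
1 | 2-bromo-3-hydroxybenzaldehyde | O=Cc1cccc(O)c1Br | starting material
2 | 3-(benzyloxy)-2-bromobenzaldehyde | O=Cc1cccc(OCc2ccccc2)c1Br | intermediate
3 | 1-(benzyloxy)-2-bromo-3-(2-methoxyethenyl)benzene (E/Z mixture, not isolated) | COC=Cc1cccc(OCc2ccccc2)c1Br | intermediate
4 | 2-[3-(benzyloxy)-2-bromophenyl]acetaldehyde | O=CCc1cccc(OCc2ccccc2)c1Br | intermediate
5 | 2-[3-(benzyloxy)-2-bromophenyl]acetic acid | OC(=O)Cc1cccc(OCc2ccccc2)c1Br | intermediate
6 | 2,2,6-trimethyl-4H-1,3-dioxin-4-one | CC1=CC(=O)OC(C)(C)O1 | starting material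
7 | 2-[3-(benzyloxy)-2-bromophenyl]-1-(1H-imidazol-1-yl)ethan-1-one (not isolated) | O=C(Cc1cccc(OCc2ccccc2)c1Br)n1ccnc1 | intermediate
8 | 6-{3-[3-(benzyloxy)-2-bromophenyl]-2-oxopropyl}-2,2-dimethyl-4H-1,3-dioxin-4-one | CC1(C)OC(=O)C=C(CC(=O)Cc2cccc(OCc3ccccc3)c2Br)O1 | intermediate
9 | 6-[3-(benzyloxy)-2-bromophenyl]-3,5-dioxohex-1-en-1-one (acylketene, not isolated) | O=C=CC(=O)CC(=O)Cc1cccc(OCc2ccccc2)c1Br | intermediate
10 | 6-{[3-(benzyloxy)-2-bromophenyl]methyl}-4-hydroxy-2H-pyran-2-one | O=c1cc(O)cc(Cc2cccc(OCc3ccccc3)c2Br)o1 | intermediate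
11 | ethyl 3-oxo-3-phenylpropanoate | CCOC(=O)CC(=O)c1ccccc1 | starting material
12 | ethyl (2Z)-3-phenyl-3-[(triethylsilyl)oxy]prop-2-enoate | CCOC(=O)/C=C(\O[Si](CC)(CC)CC)c1ccccc1 | intermediate
13 | trilithio derivative of 10: lithium pyranon-4-olate, benzylic C–Li, aryl C–Li in place of Br (not isolated) | [Li]Oc1cc(C([Li])c2cccc(OCc3ccccc3)c2[Li])oc(=O)c1 | intermediate
14 | dilithio (Z)-β-silyloxy enone: aryl ketone of 13 with the 3-phenyl-3-[(triethylsilyl)oxy]prop-2-enoyl group (not isolated) | [Li]Oc1cc(C([Li])c2cccc(OCc3ccccc3)c2C(=O)/C=C(\O[Si](CC)(CC)CC)c2ccccc2)oc(=O)c1 | intermediate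
15 | rac-(3R,4S)-8-(benzyloxy)-4-(4-hydroxy-2-oxo-2H-pyran-6-yl)-3-phenyl-3-[(triethylsilyl)oxy]-3,4-dihydronaphthalen-1(2H)-one (racemate, one enantiomer drawn) | O=C1C[C@](O[Si](CC)(CC)CC)(c2ccccc2)[C@H](c2cc(O)cc(=O)o2)c2cccc(OCc3ccccc3)c21 | intermediate
16 | rac-(3R,4S)-8-hydroxy-4-(4-hydroxy-2-oxo-2H-pyran-6-yl)-3-phenyl-3-[(triethylsilyl)oxy]-3,4-dihydronaphthalen-1(2H)-one (racemate, one enantiomer drawn) | O=C1C[C@](O[Si](CC)(CC)CC)(c2ccccc2)[C@H](c2cc(O)cc(=O)o2)c2cccc(O)c21 | intermediate
17 | rac-(3R,4R)-3,8-dihydroxy-4-(4-hydroxy-2-oxo-2H-pyran-6-yl)-3-phenyl-3,4-dihydronaphthalen-1(2H)-one (racemate, one enantiomer drawn) | O=C1C[C@](O)(c2ccccc2)[C@H](c2cc(O)cc(=O)o2)c2cccc(O)c21 | intermediate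
18 | (3R,4R)-3,8-dihydroxy-4-(4-hydroxy-2-oxo-2H-pyran-6-yl)-3-phenyl-3,4-dihydronaphthalen-1(2H)-one (single enantiomer) | O=C1C[C@](O)(c2ccccc2)[C@H](c2cc(O)cc(=O)o2)c2cccc(O)c21 | intermediate
19 | 6-(4,5-dihydroxy-2-phenylnaphthalen-1-yl)-4-hydroxy-2H-pyran-2-one | O=c1cc(O)cc(-c2c(-c3ccccc3)cc(O)c3c(O)cccc23)o1 | intermediate
20 | (3R,4R)-4-{3-[(dimethylamino)methyl]-4-hydroxy-2-oxo-2H-pyran-6-yl}-3,8-dihydroxy-3-phenyl-3,4-dihydronaphthalen-1(2H)-one | O=C1C[C@](O)(c2ccccc2)[C@H](c2cc(O)c(CN(C)C)c(=O)o2)c2cccc(O)c21 | intermediate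
21 | wailupemycin I | O=C1C[C@](O)(c2ccccc2)[C@H](c2cc(O)c(Cc3c(O)cc(-c4c(-c5ccccc5)cc(O)c5c(O)cccc45)oc3=O)c(=O)o2)c2cccc(O)c21 | target

**Step count**
Total: 13 steps. Longest linear sequence: 11 steps (1, 2, 3, 4, 5, 7, 8, 9, 10, 12, 13).

**Steps most likely to fail**

1. Step 7 (proposed new method). What may go wrong:
- proton transfer from the benzylic position to the aryllithium before acylation;
- transfer of the silyl group to ethoxide before ring closure, which leaves an unreactive diketonate;
- loss of silanolate from the cyclised enolate with aromatisation to the naphthol;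
- poor facial selectivity in the ring closure.

Fallback by known reactions only, setting out from 10 and returning at 17. The pyranone hydroxyl of 10 is benzylated (BnBr, K2CO3, DMF) to 4-(benzyloxy)-6-{[3-(benzyloxy)-2-bromophenyl]methyl}-2H-pyran-2-one F1, in which the benzylic C–H is acidic enough for a mild-base aldol. From 11, MeNHOMe·HCl and i-PrMgCl give the Weinreb amide N-methoxy-N-methyl-3-oxo-3-phenylpropanamide F2. F1 is deprotonated at the benzylic carbon with LiN(i-Pr)2 (1.05 equiv), exchanged with t-BuLi (3.1 equiv, one of which regenerates the amide base) and acylated with the sodium enolate of F2 (NaH). This Weinreb ketone synthesis should give, after work-up, 1-{2-(benzyloxy)-6-[(4-(benzyloxy)-2-oxo-2H-pyran-6-yl)methyl]phenyl}-3-phenylpropane-1,3-dione F3. The biomimetic intramolecular aldol of the benzylic carbon onto the benzoyl carbonyl at pH 8–9 (phosphate buffer/THF) would then give, under thermodynamic control, rac-(3R,4R)-8-(benzyloxy)-4-[4-(benzyloxy)-2-oxo-2H-pyran-6-yl]-3-hydroxy-3-phenyl-3,4-dihydronaphthalen-1(2H)-one F4. Hydrogenolysis of both benzyl ethers (H2, Pd/C) returns to 17.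

2. Step 10. What may go wrong: the diastereomeric salts may not differ enough in solubility, or the amine may promote epimerisation at the benzylic centre or retro-aldol in solution.

Fallback from 17 to 18: preparative enantioselective chromatography (supercritical CO2/MeOH on an immobilised amylose tris(3,5-dimethylphenylcarbamate) phase), with no base present. The other enantiomer again goes to step 11. This fallback makes no new compound (F0).

3. Step 13. What may go wrong: methylene scrambling through retro-Mannich and quinone-methide exchange would consume the enantiopure half as its homodimer, and the naphthalenediol carbons may be alkylated in competition.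

Fallback with reversed roles, setting out from 19 and returning at 21. Compound 19 is aminomethylated (CH2(NMe2)2, CH2Cl2) to 6-(4,5-dihydroxy-2-phenylnaphthalen-1-yl)-3-[(dimethylamino)methyl]-4-hydroxy-2H-pyran-2-one F5. F5 is heated with 18 (used as the limiting nucleophile, dioxane, 60 °C), so that 18 can only end up in the cross product 21.

**Further compounds**
F1 | step 7 | 4-(benzyloxy)-6-{[3-(benzyloxy)-2-bromophenyl]methyl}-2H-pyran-2-one | O=c1cc(OCc2ccccc2)cc(Cc2cccc(OCc3ccccc3)c2Br)o1
F2 | step 7 | N-methoxy-N-methyl-3-oxo-3-phenylpropanamide | CON(C)C(=O)CC(=O)c1ccccc1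
F3 | step 7 | 1-{2-(benzyloxy)-6-[(4-(benzyloxy)-2-oxo-2H-pyran-6-yl)methyl]phenyl}-3-phenylpropane-1,3-dione | O=C(CC(=O)c1ccccc1)c1c(OCc2ccccc2)cccc1Cc1cc(OCc2ccccc2)cc(=O)o1
F4 | step 7 | rac-(3R,4R)-8-(benzyloxy)-4-[4-(benzyloxy)-2-oxo-2H-pyran-6-yl]-3-hydroxy-3-phenyl-3,4-dihydronaphthalen-1(2H)-one | O=C1C[C@](O)(c2ccccc2)[C@H](c2cc(OCc3ccccc3)cc(=O)o2)c2cccc(OCc3ccccc3)c21
F0 | step 10 | none | none
F5 | step 13 | 6-(4,5-dihydroxy-2-phenylnaphthalen-1-yl)-3-[(dimethylamino)methyl]-4-hydroxy-2H-pyran-2-one | CN(C)Cc1c(O)cc(-c2c(-c3ccccc3)cc(O)c3c(O)cccc23)oc1=O
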